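**Retrosynthetic overview**
1. Target 11 (6,7,8,3',4'-pentamethoxyflavone): open the pyranone (O1–C2 bond and C2=C3 unsaturation) back to the 2'-hydroxychalcone 9.
2. Chalcone 9: cut the Cα–Cβ bond by an intermolecular Claisen–Schmidt aldol condensation into ring A methyl ketone 6 and ring B aldehyde 7 (veratraldehyde). This is the key C–C bond.
3. Ketone 6: Friedel–Crafts acetylation with chelation-controlled ortho-demethylation of the symmetric 1,2,3,4-tetramethoxybenzene 4.
4. Arene 4: O-methylation of phenol 3, which comes from Baeyer–Villiger oxidation of cheap 2,3,4-trimethoxybenzaldehyde 1.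
5. Ring order: rings A and B are bought as arenes; ring C (the pyranone) is the only ring formed, in the last step.

Assumption: the target has no stereocentre and is achiral, so no enantiocontrol is needed; the only stereo-element on the way is the E alkene of 9, which is consumed in the last step.

**Route**

Step 1
Reactants: 1 2,3,4-trimethoxybenzaldehyde
Product: 3 2,3,4-trimethoxyphenol, via 2,3,4-trimethoxyphenyl formate 2 (not isolated)
Conditions: mCPBA (1.3 equiv), CH2Cl2, 0 °C to rt; then 2 M aq NaOH, THF, rt, N2; HCl to pH 6, NaHCO3 wash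
Reagents that add atoms: mCPBA (3-chloroperoxybenzoic acid), OOC(=O)c1cccc(Cl)c1
Why: Baeyer–Villiger (Dakin-type) oxidation, in which the electron-rich aryl group with ortho and para methoxy groups migrates in preference to hydride, followed by saponification of the aryl formate; no stereocentre is formed.

Step 2
Reactants: 3 2,3,4-trimethoxyphenol
Product: 4 1,2,3,4-tetramethoxybenzene
Conditions: MeI (1.5 equiv), K2CO3 (2 equiv), acetone, reflux
Reagents that add atoms: iodomethane, CI
Why: Williamson ether synthesis (SN2 O-methylation of the phenoxide) gives a symmetric arene whose two free positions are equivalent, so the next acylation has no regiochemical ambiguity.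

Step 3
Reactants: 4 1,2,3,4-tetramethoxybenzene
Product: 6 1-(2-hydroxy-3,4,5-trimethoxyphenyl)ethanone, via 2,3,4,5-tetramethoxyacetophenone 5 (not isolated)
Conditions: AcCl (1.2 equiv), AlCl3 (2.5 equiv), CH2Cl2, 0 °C to rt; ice/1 M HCl quench
Reagents that add atoms: acetyl chloride, CC(Cl)=O
Why: Friedel–Crafts acylation at one of the two equivalent free positions, after which AlCl3 chelated between the ketone oxygen and the ortho methoxy oxygen cleaves only that methyl ether (chelation-controlled demethylation), placing the free phenol where the pyranone oxygen is needed.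

Step 4
Reactants: 6 1-(2-hydroxy-3,4,5-trimethoxyphenyl)ethanone; 7 veratraldehyde (3,4-dimethoxybenzaldehyde)
Product: 9 (E)-3-(3,4-dimethoxyphenyl)-1-(2-hydroxy-3,4,5-trimethoxyphenyl)prop-2-en-1-one, via racemic aldol adduct 8 (not isolated)
Conditions: KOH (50% aq, 10 equiv), EtOH, 0 °C to rt, 24–48 h; then cold 2 M HCl
Reagents that add atoms: none
Why: Claisen–Schmidt (crossed aldol) condensation, in which only the methyl ketone can enolise, the intermolecular aldol addition forms the future C2–C3 bond, and E1cB dehydration removes the carbinol centre of 8 to give the conjugated E alkene under thermodynamic control.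

Step 5
Reactants: 9 (E)-3-(3,4-dimethoxyphenyl)-1-(2-hydroxy-3,4,5-trimethoxyphenyl)prop-2-en-1-one
Product: 11 2-(3,4-dimethoxyphenyl)-6,7,8-trimethoxy-4H-chromen-4-one (target), via racemic flavanone 10 (not isolated)
Conditions: I2 (10 mol%), DMSO, 130 °C, 2–3 h; aq Na2S2O3 wash
Reagents that add atoms: none
Why: Intramolecular oxa-Michael addition of the phenol closes ring C to the flavanone, which iodine with DMSO as terminal oxidant dehydrogenates to the chromone (oxidative cyclisation), erasing the transient C2 stereocentre so that the achiral target results.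

**Compound list**

| No. | Name | SMILES | Role |
|---|---|---|---|
| 1 | 2,3,4-trimethoxybenzaldehyde | COc1ccc(C=O)c(OC)c1OC | starting material |
| 2 | 2,3,4-trimethoxyphenyl formate | COc1ccc(OC=O)c(OC)c1OC | intermediate (not isolated) |
| 3 | 2,3,4-trimethoxyphenol | COc1ccc(O)c(OC)c1OC | intermediate |
| 4 | 1,2,3,4-tetramethoxybenzene | COc1ccc(OC)c(OC)c1OC | intermediate |
| 5 | 2,3,4,5-tetramethoxyacetophenone | CC(=O)c1cc(OC)c(OC)c(OC)c1OC | intermediate (not isolated) |
| 6 | 1-(2-hydroxy-3,4,5-trimethoxyphenyl)ethanone | CC(=O)c1cc(OC)c(OC)c(OC)c1O | intermediate |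
| 7 | veratraldehyde (3,4-dimethoxybenzaldehyde) | COc1ccc(C=O)cc1OC | starting material |
| 8 | 3-(3,4-dimethoxyphenyl)-3-hydroxy-1-(2-hydroxy-3,4,5-trimethoxyphenyl)propan-1-one (racemic) | COc1ccc(C(O)CC(=O)c2cc(OC)c(OC)c(OC)c2O)cc1OC | intermediate (not isolated) |
| 9 | (E)-3-(3,4-dimethoxyphenyl)-1-(2-hydroxy-3,4,5-trimethoxyphenyl)prop-2-en-1-one | COc1ccc(/C=C/C(=O)c2cc(OC)c(OC)c(OC)c2O)cc1OC | intermediate |
| 10 | 2-(3,4-dimethoxyphenyl)-6,7,8-trimethoxychroman-4-one (racemic) | COc1ccc(C2CC(=O)c3cc(OC)c(OC)c(OC)c3O2)cc1OC | intermediate (not isolated) |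
| 11 | 2-(3,4-dimethoxyphenyl)-6,7,8-trimethoxy-4H-chromen-4-one | COc1ccc(-c2cc(=O)c3cc(OC)c(OC)c(OC)c3o2)cc1OC | target |

**Totals**
Total step count: 5. Longest linear sequence: 5 steps (1 → 3 → 4 → 6 → 9 → 11); aldehyde 7 is bought.

**Three steps most likely to fail, with fallbacks**

Step 3 (acylation with mono-demethylation; risk of incomplete or double demethylation). The fallback sets out from 3 and comes back to the route at 6, so step 2 is skipped. Phenol 3 is acetylated (Ac2O, pyridine, CH2Cl2, rt) to 2,3,4-trimethoxyphenyl acetate F1. A Fries rearrangement (BF3·OEt2, AcOH, 90 °C, then aqueous work-up) moves the acetyl group to the only free ortho position, the para position being blocked. This gives 6 directly, with no ether cleavage to control.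

Step 4 (aldol condensation; the phenoxide–enolate dianion of 6 is a sluggish nucleophile, and flavanone formation or Cannizzaro loss of 7 may compete). The fallback sets out from 4 and comes back at 9. The acylation is stopped at the ketone (AcCl 1.05 equiv, AlCl3 1.1 equiv, CH2Cl2, −10 °C, short contact) and 5 is isolated. The non-phenolic ketone 5 condenses readily with 7 (NaOH, EtOH, rt) to (E)-3-(3,4-dimethoxyphenyl)-1-(2,3,4,5-tetramethoxyphenyl)prop-2-en-1-one F2. BCl3 (1.2 equiv, CH2Cl2, −78 to 0 °C, then water) then removes only the methoxy group ortho to the carbonyl through chelation, giving 9.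

Step 5 (oxidative cyclisation; risk of ring iodination, ether cleavage at 130 °C, or stalling at flavanone 10). The fallback sets out from 6 and comes back at 11, and avoids any oxidation by bringing ring B in at the acid oxidation level. The dianion of 6 (LiN(SiMe3)2, 3.5 equiv, THF, −78 °C) undergoes an intermolecular Claisen condensation with commercial 3,4-dimethoxybenzoyl chloride (COc1ccc(C(Cl)=O)cc1OC), −78 °C to rt, giving 1-(3,4-dimethoxyphenyl)-3-(2-hydroxy-3,4,5-trimethoxyphenyl)propane-1,3-dione F3. Acid cyclodehydration (H2SO4 cat., AcOH, 100 °C) closes ring C to 11.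

**Further compounds**
F1 | step 3 | 2,3,4-trimethoxyphenyl acetate | CC(=O)Oc1ccc(OC)c(OC)c1OC
F2 | step 4 | (E)-3-(3,4-dimethoxyphenyl)-1-(2,3,4,5-tetramethoxyphenyl)prop-2-en-1-one | COc1ccc(/C=C/C(=O)c2cc(OC)c(OC)c(OC)c2OC)cc1OC
F3 | step 5 | 1-(3,4-dimethoxyphenyl)-3-(2-hydroxy-3,4,5-trimethoxyphenyl)propane-1,3-dione | COc1ccc(C(=O)CC(=O)c2cc(OC)c(OC)c(OC)c2O)cc1OC
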